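## Retrosynthetic overview

1. Oxolane numbering used here: O1, C2 (aryl), C3 (methyl), C4 (carbinol side chain), C5 (CH2). The last C–C bond is carbinol carbon–aryl, made by adding aryl Grignard 18 to the C4 carbaldehyde 17 (Felkin–Anh/chelate control sets the carbinol centre).
2. The aldehyde carbon and the C3 methyl carbon are cis on the ring, so they are traced back to the C=O and OCH2 of a cis-fused γ-lactone (furo[3,4-c]furanone 12). The lactone is unzipped via the Weinreb amide, and CH2OH is taken to CH3 through the iodide.
3. Key disconnection: bonds O1–C2 and C4–C5 of the oxolane in 12. Formaldehyde (O1 and C5) is added across the donor–acceptor cyclopropane 9 in one formal [3+2] step.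
4. Enabling feature: C2 is benzylic to the electron-rich 3,4-dimethoxyphenyl ring (donor), and C4 is alpha to the future carbinol carbon, which can be carried as a carbonyl (acceptor). C2–C3–C4 is therefore a latent 1,3-zwitterion, i.e. a cyclopropane, and the cis C3/C4 relation allows the lactone tether that fixes C4.
5. Ring order: cyclopropane and γ-lactone together (step 5, the only catalytic asymmetric step), then the oxolane (step 6), then lactone opening (step 7).

Key step: step 6

Assumption: Rh2(5R-MEPY)4 is taken to give the (1S,5R)-configured 3-oxabicyclo[3.1.0]hexan-2-one core, by analogy with simple allylic diazoacetates; if the sense of induction were opposite, Rh2(5S-MEPY)4 would be used.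

## Route

Step 1
Reactants: 1 4-iodo-1,2-dimethoxybenzene; 2 prop-2-yn-1-ol
Product: 3 3-(3,4-dimethoxyphenyl)prop-2-yn-1-ol
Conditions: PdCl2(PPh3)2 (2 mol %), CuI (4 mol %), Et3N, THF, rt
Reagents that add atoms: none
Why: Sonogashira coupling of an electron-rich aryl iodide with a terminal alkyne is reliable and tolerates the free hydroxyl; no stereocentre is formed.

Step 2
Reactants: 3 3-(3,4-dimethoxyphenyl)prop-2-yn-1-ol
Product: 4 (Z)-3-(3,4-dimethoxyphenyl)prop-2-en-1-ol
Conditions: H2 (1 atm), Lindlar catalyst (Pd on CaCO3 poisoned with Pb(OAc)2), quinoline, EtOAc, rt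
Reagents that add atoms: none
Why: Lindlar semihydrogenation adds H2 syn on the poisoned palladium surface and should stop at the Z-alkene, the geometry that later places the aryl group endo on the cyclopropane.

Step 3
Reactants: 4 (Z)-3-(3,4-dimethoxyphenyl)prop-2-en-1-ol; 5 bromoacetyl bromide
Product: 6 (Z)-3-(3,4-dimethoxyphenyl)prop-2-en-1-yl bromoacetate
Conditions: NaHCO3, MeCN, 0 °C
Reagents that add atoms: none
Why: O-acylation of a primary allylic alcohol with an acyl bromide, buffered by bicarbonate so that the acid-sensitive Z-cinnamyl system should not ionise or isomerise.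

Step 4
Reactants: 6 (Z)-3-(3,4-dimethoxyphenyl)prop-2-en-1-yl bromoacetate
Product: 8 (Z)-3-(3,4-dimethoxyphenyl)prop-2-en-1-yl diazoacetate, via N-alkylated ditosylhydrazide 7 (not isolated)
Conditions: N,N'-ditosylhydrazine (2 equiv), DBU (5 equiv), THF, 0 °C
Reagents that add atoms: N,N'-ditosylhydrazine, Cc1ccc(S(=O)(=O)NNS(=O)(=O)c2ccc(C)cc2)cc1
Why: Diazoacetate synthesis by the N,N'-ditosylhydrazine method: N-alkylation by the bromoacetate gives 7, which loses two p-toluenesulfinate units under DBU to unveil the diazo group under mild, non-acidic conditions.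

Step 5
Reactants: 8 (Z)-3-(3,4-dimethoxyphenyl)prop-2-en-1-yl diazoacetate
Product: 9 (1S,5R,6S)-6-(3,4-dimethoxyphenyl)-3-oxabicyclo[3.1.0]hexan-2-one (aryl endo, cis to the lactone ring)
Conditions: Rh2(5R-MEPY)4 (1 mol %), CH2Cl2, reflux, slow addition of 8
Reagents that add atoms: none
Why: Chiral dirhodium carboxamidate-catalysed intramolecular cyclopropanation of an allylic diazoacetate: carbene transfer is stereospecific for the Z-alkene (aryl ends endo), the cis ring fusion is obligatory, and the ligand pocket selects the alkene face, so all three cyclopropane stereocentres, including the future methyl-bearing carbon, are set in this one catalytic asymmetric event.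

Step 6
Reactants: 9 (1S,5R,6S)-6-(3,4-dimethoxyphenyl)-3-oxabicyclo[3.1.0]hexan-2-one; 10 1,3,5-trioxane (formaldehyde source, 2 equiv)
Product: 12 (3aR,4S,6aR)-4-(3,4-dimethoxyphenyl)tetrahydro-1H,3H-furo[3,4-c]furan-1-one, via oxocarbenium silyl ketene acetal 11 (not isolated)
Conditions: TMSOTf (0.3 equiv), 2,6-di-tert-butyl-4-methylpyridine (0.1 equiv), CH2Cl2, −78 to −30 °C; Et3N quench
Reagents that add atoms: none
Why: Proposed new method: a silyl-triflate-catalysed formal [3+2] annulation of a donor–acceptor cyclopropane with formaldehyde, whose closest known relative is the Lewis-acid-catalysed (Sn(OTf)2, SnCl4, AlCl3) cycloaddition of 2-arylcyclopropane-1,1-diesters with aldehydes, stereospecific with inversion at the aryl-bearing carbon; new here is that a single lactone carbonyl serves as acceptor, which the strongly donating 3,4-dimethoxyphenyl group, the strain of the bicyclo[3.1.0] lactone and O-silylation are expected to offset. Mechanism: TMSOTf silylates the lactone carbonyl, the oxygen of formaldehyde (released from 10) attacks the benzylic cyclopropane carbon anti to the breaking bond to the alpha carbon and gives 11, whose silyl ketene acetal carbon then adds to the O-alkyl oxocarbenium carbon and returns the silyl cation. The oxolane closes in a 5-(enolexo)-endo-trig Mukaiyama-aldol-type step. The aryl-bearing carbon is set by SN2-like inversion of the endo-aryl cyclopropane carbon (the aryl ends trans to the neighbouring ring-fusion substituent, on the convex face), the carbon that will carry the methyl group is taken over untouched from 9, and the alpha carbon is fixed by the lactone tether because only the cis-fused bicyclo[3.3.0] product can form. The step needs cleavage of the cyclopropane bond to the aryl-bearing carbon rather than to the other ring-fusion carbon, which the aryl donor secures, and capture before free ionisation, which low temperature, excess formaldehyde and the non-nucleophilic triflate should favour; the non-epimerisable ring-fusion stereocentre protects the enantiomeric purity in any case, so only the aryl-bearing centre is at stake.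

Step 7
Reactants: 12 (3aR,4S,6aR)-4-(3,4-dimethoxyphenyl)tetrahydro-1H,3H-furo[3,4-c]furan-1-one
Product: 13 (3R,4R,5S)-5-(3,4-dimethoxyphenyl)-4-(hydroxymethyl)-N-methoxy-N-methyloxolane-3-carboxamide
Conditions: MeNH(OMe)·HCl (3 equiv), Me3Al (3 equiv), CH2Cl2, 0 °C to rt; product used crude
Reagents that add atoms: N,O-dimethylhydroxylamine hydrochloride, CNOC.Cl
Why: Weinreb aminolysis of a γ-lactone by the aluminium amide attacks only the acyl carbon, leaves the alpha stereocentre untouched, frees the primary alcohol and gives an amide that can later be stopped at the aldehyde level.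

Step 8
Reactants: 13 (3R,4R,5S)-5-(3,4-dimethoxyphenyl)-4-(hydroxymethyl)-N-methoxy-N-methyloxolane-3-carboxamide
Product: 14 (3R,4S,5S)-5-(3,4-dimethoxyphenyl)-4-(iodomethyl)-N-methoxy-N-methyloxolane-3-carboxamide
Conditions: I2, PPh3, imidazole, CH2Cl2, 0 °C to rt
Reagents that add atoms: iodine, II
Why: Appel-type (Garegg–Samuelsson) iodination converts the primary alcohol into the iodide through an alkoxyphosphonium ion and SN2 attack by iodide at the primary carbon, touching no stereocentre.

Step 9
Reactants: 14 (3R,4S,5S)-5-(3,4-dimethoxyphenyl)-4-(iodomethyl)-N-methoxy-N-methyloxolane-3-carboxamide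
Product: 15 (3R,4S,5S)-5-(3,4-dimethoxyphenyl)-N-methoxy-N,4-dimethyloxolane-3-carboxamide
Conditions: nBu3SnH (1.5 equiv), AIBN (cat.), toluene, 80 °C
Reagents that add atoms: none
Why: Radical-chain dehalogenation with tin hydride reduces the primary C–I bond to C–H under neutral conditions, which should leave the benzylic ether and the C–H alpha to the amide intact.

Step 10
Reactants: 15 (3R,4S,5S)-5-(3,4-dimethoxyphenyl)-N-methoxy-N,4-dimethyloxolane-3-carboxamide
Product: 17 (3R,4S,5S)-5-(3,4-dimethoxyphenyl)-4-methyloxolane-3-carbaldehyde, via aluminium hemiaminal 16 (not isolated)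
Conditions: iBu2AlH (1.3 equiv), THF, −78 °C; cold aq. potassium sodium tartrate; aldehyde used at once
Reagents that add atoms: none
Why: Weinreb amide reduction stops at the chelated tetrahedral adduct 16, which releases the aldehyde only on cold aqueous work-up, so over-reduction and epimerisation of the cis alpha centre should be kept low.

Step 11
Reactants: 17 (3R,4S,5S)-5-(3,4-dimethoxyphenyl)-4-methyloxolane-3-carbaldehyde; 18 (3,4-dimethoxyphenyl)magnesium bromide (0.5 M in THF, 2 equiv)
Product: 19 (R)-(3,4-dimethoxyphenyl)[(3R,4S,5S)-5-(3,4-dimethoxyphenyl)-4-methyloxolan-3-yl]methanol (CNP0269167.1)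
Conditions: THF, −78 °C; then H2O/NH4Cl work-up
Reagents that add atoms: none
Why: Grignard 1,2-addition to an alpha-branched aldehyde under Felkin–Anh control, reinforced by a magnesium chelate between the aldehyde oxygen and the ring oxygen: the aryl nucleophile attacks anti to the methyl-bearing ring carbon, which should give the (R)-carbinol.

## Compound list

1 | 4-iodo-1,2-dimethoxybenzene | COc1ccc(I)cc1OC | starting material
2 | prop-2-yn-1-ol | C#CCO | starting material
3 | 3-(3,4-dimethoxyphenyl)prop-2-yn-1-ol | COc1ccc(C#CCO)cc1OC | intermediate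
4 | (Z)-3-(3,4-dimethoxyphenyl)prop-2-en-1-ol | COc1ccc(/C=C\CO)cc1OC | intermediate
5 | bromoacetyl bromide | BrCC(Br)=O | starting material
6 | (Z)-3-(3,4-dimethoxyphenyl)prop-2-en-1-yl bromoacetate | COc1ccc(/C=C\COC(=O)CBr)cc1OC | intermediate
7 | (Z)-3-(3,4-dimethoxyphenyl)prop-2-en-1-yl 2-[1,2-bis(4-methylphenylsulfonyl)hydrazin-1-yl]acetate | COc1ccc(/C=C\COC(=O)CN(NS(=O)(=O)c2ccc(C)cc2)S(=O)(=O)c2ccc(C)cc2)cc1OC | intermediate (not isolated)
8 | (Z)-3-(3,4-dimethoxyphenyl)prop-2-en-1-yl diazoacetate | COc1ccc(/C=C\COC(=O)C=[N+]=[N-])cc1OC | intermediate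
9 | (1S,5R,6S)-6-(3,4-dimethoxyphenyl)-3-oxabicyclo[3.1.0]hexan-2-one | COc1ccc([C@H]2[C@H]3COC(=O)[C@@H]23)cc1OC | intermediate
10 | 1,3,5-trioxane | C1OCOCO1 | starting material
11 | O-methylidene oxonium of the ring-opened 2-(trimethylsilyloxy)-4,5-dihydrofuran, triflate salt | C=[O+][C@H](c1ccc(OC)c(OC)c1)[C@H]1COC(O[Si](C)(C)C)=C1.[O-]S(=O)(=O)C(F)(F)F | intermediate (not isolated)
12 | (3aR,4S,6aR)-4-(3,4-dimethoxyphenyl)tetrahydro-1H,3H-furo[3,4-c]furan-1-one | COc1ccc([C@H]2OC[C@H](C(=O)OC3)[C@@H]23)cc1OC | intermediate
13 | (3R,4R,5S)-5-(3,4-dimethoxyphenyl)-4-(hydroxymethyl)-N-methoxy-N-methyloxolane-3-carboxamide | COc1ccc([C@H]2OC[C@H](C(=O)N(C)OC)[C@@H]2CO)cc1OC | intermediate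
14 | (3R,4S,5S)-5-(3,4-dimethoxyphenyl)-4-(iodomethyl)-N-methoxy-N-methyloxolane-3-carboxamide | COc1ccc([C@H]2OC[C@H](C(=O)N(C)OC)[C@@H]2CI)cc1OC | intermediate
15 | (3R,4S,5S)-5-(3,4-dimethoxyphenyl)-N-methoxy-N,4-dimethyloxolane-3-carboxamide | COc1ccc([C@H]2OC[C@H](C(=O)N(C)OC)[C@@H]2C)cc1OC | intermediate
16 | diisobutylaluminium hemiaminal of 15 (mixture at the hemiaminal carbon) | COc1ccc([C@H]2OC[C@H](C(O[Al](CC(C)C)CC(C)C)N(C)OC)[C@@H]2C)cc1OC | intermediate (not isolated)
17 | (3R,4S,5S)-5-(3,4-dimethoxyphenyl)-4-methyloxolane-3-carbaldehyde | COc1ccc([C@H]2OC[C@H](C=O)[C@@H]2C)cc1OC | intermediate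
18 | (3,4-dimethoxyphenyl)magnesium bromide | COc1ccc([Mg]Br)cc1OC | starting material
19 | (R)-(3,4-dimethoxyphenyl)[(3R,4S,5S)-5-(3,4-dimethoxyphenyl)-4-methyloxolan-3-yl]methanol | COc1ccc([C@H]2OC[C@H]([C@@H](O)c3ccc(OC)c(OC)c3)[C@@H]2C)cc1OC | target

## Step count and risks

Total steps: 11. Longest linear sequence: 11 steps (from 1).

Steps most likely to fail:

1. Step 6 (Proposed new method). The single lactone acceptor may not activate the cyclopropane enough, or the benzylic carbon may ionise before it is captured, which would erode the inversion at the aryl-bearing centre. Lewis-acid-activated formaldehyde may also hydroxymethylate the electron-rich arene. The fallback uses the doubly activated cyclopropane of the known diester type and sets out from 4. Acylation with methyl 3-chloro-3-oxopropanoate (pyridine, CH2Cl2, 0 °C) would give methyl (Z)-3-(3,4-dimethoxyphenyl)prop-2-en-1-yl malonate F1. Regitz diazo transfer (4-acetamidobenzenesulfonyl azide, Et3N, MeCN) would give the diazomalonate F2. Intramolecular cyclopropanation with a monovalent copper catalyst ([Cu(MeCN)4]PF6 and a chiral bis(oxazoline) ligand) would give methyl (1S,5R,6R)-6-(3,4-dimethoxyphenyl)-2-oxo-3-oxabicyclo[3.1.0]hexane-1-carboxylate F3; the enantiomeric excess is expected to be lower than in step 5 and would be raised by crystallisation. The established Sn(OTf)2-catalysed [3+2] cycloaddition with paraformaldehyde (CH2Cl2, rt or below) would give methyl (3aR,4S,6aR)-4-(3,4-dimethoxyphenyl)-1-oxotetrahydrofuro[3,4-c]furan-6a-carboxylate F4. Krapcho demethoxycarbonylation (LiCl, wet DMSO, 140 °C) comes back to the route at 12, since the cis ring fusion forces reprotonation to the same configuration.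

2. Step 8. The amide oxygen may attack the activated primary carbon, so that the Weinreb amine is lost and lactone 12 is re-formed on work-up. The fallback avoids electrophilic activation of that carbon and sets out from 13. Acylation with O-phenyl chlorothionoformate (pyridine, DMAP, CH2Cl2) would give the O-phenyl thionocarbonate of 13 F5. Barton–McCombie deoxygenation (nBu3SnH, AIBN, toluene, 110 °C) comes back to the route at 15, bypassing 14.

3. Step 11. The cis-configured aldehyde may epimerise at its alpha carbon before or during the addition, and the facial selectivity may be poor. The fallback never frees the aldehyde and sets out from 15. Addition of 18 to the Weinreb amide (THF, 0 °C) would give (3,4-dimethoxyphenyl)[(3R,4S,5S)-5-(3,4-dimethoxyphenyl)-4-methyloxolan-3-yl]methanone F6. Reagent-controlled Corey–Bakshi–Shibata reduction (the 2-methyl-CBS-oxazaborolidine enantiomer that gives the (R)-carbinol, BH3·SMe2, THF, −20 °C) comes back to the route at 19. Reagent control is needed here because hydride addition under substrate control is expected to favour the carbinol epimer.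

Further compounds

F1 | step 6 | methyl (Z)-3-(3,4-dimethoxyphenyl)prop-2-en-1-yl malonate | COc1ccc(/C=C\COC(=O)CC(=O)OC)cc1OC
F2 | step 6 | 1-methyl 3-[(Z)-3-(3,4-dimethoxyphenyl)prop-2-en-1-yl] 2-diazomalonate | COc1ccc(/C=C\COC(=O)C(=[N+]=[N-])C(=O)OC)cc1OC
F3 | step 6 | methyl (1S,5R,6R)-6-(3,4-dimethoxyphenyl)-2-oxo-3-oxabicyclo[3.1.0]hexane-1-carboxylate | COc1ccc([C@H]2[C@H]3COC(=O)[C@@]23C(=O)OC)cc1OC
F4 | step 6 | methyl (3aR,4S,6aR)-4-(3,4-dimethoxyphenyl)-1-oxotetrahydrofuro[3,4-c]furan-6a-carboxylate | COc1ccc([C@H]2OC[C@](C(=O)OC)(C(=O)OC3)[C@@H]23)cc1OC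
F5 | step 8 | O-{[(2S,3R,4R)-2-(3,4-dimethoxyphenyl)-4-[methoxy(methyl)carbamoyl]oxolan-3-yl]methyl} O-phenyl carbonothioate | COc1ccc([C@H]2OC[C@H](C(=O)N(C)OC)[C@@H]2COC(=S)Oc2ccccc2)cc1OC
F6 | step 11 | (3,4-dimethoxyphenyl)[(3R,4S,5S)-5-(3,4-dimethoxyphenyl)-4-methyloxolan-3-yl]methanone | COc1ccc([C@H]2OC[C@H](C(=O)c3ccc(OC)c(OC)c3)[C@@H]2C)cc1OC
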